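**Retrosynthetic overview**

1. Numbering: 3,7-dioxabicyclo[3.3.0]octane core, C1/C5 ring fusion, C2 carries the phenol ring, C6 the prenyloxyaryl ring. Target 25 ⇐ aryl silyl ether 24 by O–Si cleavage.
2. 24 ⇐ C6–aryl bond: potassium aryltrifluoroborate 22 plus the oxocarbenium ion O7=C6(+), itself generated in the same flask from the 2,3-dihydrofuran MOM ether 16 by C4–C5 ring closure (the MOM CH2 becomes C4).
3. Enabling feature: C6 is bonded to ring oxygen O7 on a cis-fused bicyclo[3.3.0] core, so it can be carried as a cation with one open (convex) face. Its neighbour C5 is the β-carbon of the enol ether O7–C6=C5 and is linked to the benzylic oxygen O3 through one formaldehyde-level carbon, C4.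
4. 16 ⇐ lactol 14 ⇐ pentenol 11 ⇐ Evans syn-aldol of pentenoyl imide 6 with silylated vanillin 2, which sets C1 and C2.
5. Ring order: O7 ring first (lactol, then dihydrofuran, steps 6–7); O3 ring and the C6–aryl bond together in step 10.

Key step: step 10

Remark: the target SMILES encodes the all-exo, cis-fused (pinoresinol-type) isomer with 1S,2R,5S,6R; the precursors are named with the same atom numbers.

**Route**

Step 1
Reactants: 1 vanillin
Product: 2 3-methoxy-4-(triisopropylsilyloxy)benzaldehyde
Conditions: TIPSCl, imidazole, DMF, rt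
Reagents that add atoms: triisopropylsilyl chloride, CC(C)[Si](Cl)(C(C)C)C(C)C
Why: Phenol O-silylation should give an aryl TIPS ether that tolerates the base, hydride and Lewis-acid steps ahead and leaves with fluoride at the end.

Step 2
Reactants: 3 (R)-4-benzyl-1,3-oxazolidin-2-one; 4 pent-4-enoyl chloride
Product: 6 (R)-4-benzyl-3-(pent-4-enoyl)-1,3-oxazolidin-2-one, via lithium oxazolidinide 5 (not isolated)
Conditions: n-BuLi, THF, −78 °C; then 4, −78 → 0 °C
Reagents that add atoms: none
Why: N-acylation of the lithiated oxazolidinone with the acid chloride is standard imide formation and touches no stereocentre.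

Step 3
Reactants: 6 (R)-4-benzyl-3-(pent-4-enoyl)-1,3-oxazolidin-2-one; 2 3-methoxy-4-(triisopropylsilyloxy)benzaldehyde
Product: 8 (R)-4-benzyl-3-[(2R)-2-{(R)-hydroxy[3-methoxy-4-(triisopropylsilyloxy)phenyl]methyl}pent-4-enoyl]-1,3-oxazolidin-2-one, via Z-boron enolate 7 (not isolated)
Conditions: n-Bu2BOTf, i-Pr2NEt, CH2Cl2, 0 °C; then 2, −78 → 0 °C; pH 7 buffer, MeOH, 30% H2O2, 0 °C
Reagents that add atoms: none
Why: Evans syn-aldol reaction: the Z-boron enolate should react through a closed chair (Zimmerman–Traxler) transition state on the face away from the benzyl group of the (R)-auxiliary, which sets the α-carbon (later C1) as R and the carbinol carbon (later C2) as R in a syn relationship.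

Step 4
Reactants: 8 the aldol adduct; 9 chloromethyl methyl ether
Product: 10 (R)-4-benzyl-3-[(2R)-2-{(R)-(methoxymethoxy)[3-methoxy-4-(triisopropylsilyloxy)phenyl]methyl}pent-4-enoyl]-1,3-oxazolidin-2-one
Conditions: i-Pr2NEt, n-Bu4NI (cat.), CH2Cl2, 0 °C → rt
Reagents that add atoms: none
Why: O-alkylation of the secondary benzylic hydroxyl with the α-chloro ether (MOM ether formation) under a non-nucleophilic amine base should leave both stereocentres untouched and installs the O–CH2–OMe unit whose CH2 becomes C4.

Step 5
Reactants: 10 the MOM-protected imide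
Product: 11 (2S)-2-{(R)-(methoxymethoxy)[3-methoxy-4-(triisopropylsilyloxy)phenyl]methyl}pent-4-en-1-ol
Conditions: LiBH4, MeOH (1 equiv), THF, 0 °C
Reagents that add atoms: none
Why: Reductive cleavage of the N-acyl oxazolidinone by borohydride should give the primary alcohol (later O7–C8) and release the auxiliary without touching the stereocentres, the MOM ether or the silyl ether.

Step 6
Reactants: 11 the pentenol
Product: 14 (4S)-4-{(R)-(methoxymethoxy)[3-methoxy-4-(triisopropylsilyloxy)phenyl]methyl}oxolan-2-ol (both anomers), via triol 12 (not isolated), via hydroxy aldehyde 13 (not isolated)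
Conditions: OsO4 (cat.), NaIO4, 2,6-lutidine, dioxane/H2O, rt
Reagents that add atoms: sodium periodate, [Na+].[O-]I(=O)(=O)=O; osmium tetroxide (catalytic oxygen carrier), O=[Os](=O)(=O)=O
Why: Lemieux–Johnson oxidative cleavage of the only alkene should give the aldehyde, which closes at once with the primary hydroxyl to the five-membered lactol (hemiacetal formation); the anomeric centre forms as a mixture and is erased in step 7.

Step 7
Reactants: 14 the lactol
Product: 16 triisopropyl{2-methoxy-4-[(R)-(methoxymethoxy)((3S)-2,3-dihydrofuran-3-yl)methyl]phenoxy}silane, via anomeric mesylate 15 (not isolated)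
Conditions: MsCl, Et3N, CH2Cl2, −40 °C → reflux; chromatography on Et3N-deactivated silica
Reagents that add atoms: none
Why: Lactol dehydration by anomeric sulfonylation and base-mediated β-elimination (the usual furanoid glycal synthesis) should give the cyclic enol ether as the only possible regioisomer, since C6 has C5 as its sole carbon neighbour; no stereocentre is formed.

Step 8
Reactants: 17 4-bromo-2-methoxyphenol; 18 1-bromo-3-methylbut-2-ene (prenyl bromide)
Product: 19 4-bromo-2-methoxy-1-(3-methylbut-2-enyloxy)benzene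
Conditions: K2CO3, DMF, rt
Reagents that add atoms: none
Why: Williamson ether synthesis (phenoxide SN2 at the primary allylic bromide) should give the aryl prenyl ether without C-alkylation under these mild conditions.

Step 9
Reactants: 19 the aryl bromide
Product: 22 potassium trifluoro[3-methoxy-4-(3-methylbut-2-enyloxy)phenyl]borate, via aryllithium 20 (not isolated), via lithium triisopropoxyborate 21 (not isolated)
Conditions: n-BuLi, THF, −78 °C; B(Oi-Pr)3, −78 °C → rt; then aq. KHF2, MeOH, rt
Reagents that add atoms: triisopropyl borate, CC(C)OB(OC(C)C)OC(C)C; potassium hydrogen difluoride, [K+].[F-].F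
Why: Bromine–lithium exchange, borylation of the aryllithium and fluoride exchange with KHF2 should fix boron at the carbon para to the prenyl ether and give a bench-stable aryl donor.

Step 10
Reactants: 16 the dihydrofuran MOM ether; 22 the potassium aryltrifluoroborate
Product: 24 (1S,2R,5S,6R)-6-[3-methoxy-4-(3-methylbut-2-enyloxy)phenyl]-2-[3-methoxy-4-(triisopropylsilyloxy)phenyl]-3,7-dioxabicyclo[3.3.0]octane, via bicyclic methyl acetal 23 (not isolated)
Conditions: TMSOTf (5 mol %), 2,6-di-tert-butyl-4-methylpyridine (10 mol %), CH2Cl2 (high dilution, slow addition of 16), −78 °C; then 22, BF3·OEt2, MeCN, −40 → 0 °C, same flask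
Reagents that add atoms: none
Why: Proposed new method: catalytic TMSOTf should ionise the MOM ether at its methoxy end to the oxocarbenium ion O3=C4H2(+), which the β-carbon C5 of the dihydrofuran enol ether captures (an intramolecular Mukaiyama–Prins-type acetal/enol ether addition), and the resulting ion O7=C6(+) collapses with TMSOMe to the methyl acetal 23; BF3·OEt2 then re-ionises 23 and the aryldifluoroborane formed from 22 delivers its aryl group by ipso transfer from boron to C6. The closest known reaction types are the Lewis-acid addition of acetals to vinyl ethers and Prins cyclisations of MOM ethers for the first stage, and the BF3-promoted coupling of potassium aryltrifluoroborates with cyclic O,O-acetals (C-aryl glycosylation through an oxocarbenium ion) for the second; their union in one flask on this substrate class is new. The O3 tetrahydrofuran ring (O3–C4–C5–C1–C2) closes by C4–C5 bond formation, 5-exo-trig with respect to the enol ether C5=C6 and with the C4=O3 oxocarbenium bond inside the new ring. The new stereocentre C5 is controlled by the existing centre C1: the tether C2–O3–C4 can reach C5 only on the ring face that carries C2, so the fusion must be cis. The new stereocentre C6 is controlled by the shape of the cis-fused bicyclo[3.3.0] oxocarbenium ion, whose convex face, anti to the C5–C4 bond, is the only open one; both anomers of 23 pass through this ion, so the anomeric mixture should converge on the exo-aryl (6R) product. The step needs C5 rather than C6 attack, secured by the enol ether polarisation, ring closure ahead of intermolecular capture, secured by dilution and slow addition, and a single aryl regiochemistry, secured by ipso transfer from the boron-bearing carbon para to the prenyl ether.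

Step 11
Reactants: 24 the silyl-protected furofuran
Product: 25 2-methoxy-4-{(1S,2R,5S,6R)-6-[3-methoxy-4-(3-methylbut-2-enyloxy)phenyl]-3,7-dioxabicyclo[3.3.0]octan-2-yl}phenol (target; 1R,3aS,4R,6aS in furo[3,4-c]furan numbering)
Conditions: TBAF, THF, 0 °C
Reagents that add atoms: none
Why: Fluoride-mediated cleavage of the aryl silyl ether should free the phenol while the prenyl ether, the benzylic ethers and all four stereocentres stay untouched.

**Compound list**

1 | vanillin (4-hydroxy-3-methoxybenzaldehyde) | COc1cc(C=O)ccc1O | starting material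
2 | 3-methoxy-4-(triisopropylsilyloxy)benzaldehyde | COc1cc(C=O)ccc1O[Si](C(C)C)(C(C)C)C(C)C | intermediate
3 | (R)-4-benzyl-1,3-oxazolidin-2-one | O=C1N[C@H](Cc2ccccc2)CO1 | starting material
4 | pent-4-enoyl chloride | C=CCCC(=O)Cl | starting material
5 | N-lithio-(R)-4-benzyl-1,3-oxazolidin-2-one (formed in the flask) | O=C1OC[C@@H](Cc2ccccc2)N1[Li] | intermediate
6 | (R)-4-benzyl-3-(pent-4-enoyl)-1,3-oxazolidin-2-one | C=CCCC(=O)N1C(=O)OC[C@H]1Cc1ccccc1 | intermediate
7 | (Z)-dibutylboron enolate of 6 (formed in the flask) | C=CC/C=C(\OB(CCCC)CCCC)N1C(=O)OC[C@H]1Cc1ccccc1 | intermediate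
8 | (R)-4-benzyl-3-[(2R)-2-{(R)-hydroxy[3-methoxy-4-(triisopropylsilyloxy)phenyl]methyl}pent-4-enoyl]-1,3-oxazolidin-2-one | COc1cc([C@H](O)[C@H](C(=O)N2C(=O)OC[C@H]2Cc2ccccc2)CC=C)ccc1O[Si](C(C)C)(C(C)C)C(C)C | intermediate
9 | chloromethyl methyl ether | COCCl | starting material
10 | (R)-4-benzyl-3-[(2R)-2-{(R)-(methoxymethoxy)[3-methoxy-4-(triisopropylsilyloxy)phenyl]methyl}pent-4-enoyl]-1,3-oxazolidin-2-one | COc1cc([C@H](OCOC)[C@H](C(=O)N2C(=O)OC[C@H]2Cc2ccccc2)CC=C)ccc1O[Si](C(C)C)(C(C)C)C(C)C | intermediate
11 | (2S)-2-{(R)-(methoxymethoxy)[3-methoxy-4-(triisopropylsilyloxy)phenyl]methyl}pent-4-en-1-ol | COc1cc([C@H](OCOC)[C@H](CO)CC=C)ccc1O[Si](C(C)C)(C(C)C)C(C)C | intermediate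
12 | (4S)-4-{(R)-(methoxymethoxy)[3-methoxy-4-(triisopropylsilyloxy)phenyl]methyl}pentane-1,2,5-triol, C2 epimers (formed in the flask) | COc1cc([C@H](OCOC)[C@H](CO)CC(O)CO)ccc1O[Si](C(C)C)(C(C)C)C(C)C | intermediate
13 | (3S,4R)-3-(hydroxymethyl)-4-(methoxymethoxy)-4-[3-methoxy-4-(triisopropylsilyloxy)phenyl]butanal (formed in the flask) | COc1cc([C@H](OCOC)[C@H](CO)CC=O)ccc1O[Si](C(C)C)(C(C)C)C(C)C | intermediate
14 | (4S)-4-{(R)-(methoxymethoxy)[3-methoxy-4-(triisopropylsilyloxy)phenyl]methyl}oxolan-2-ol, both anomers | COc1cc([C@H](OCOC)[C@@H]2COC(O)C2)ccc1O[Si](C(C)C)(C(C)C)C(C)C | intermediate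
15 | (4S)-4-{(R)-(methoxymethoxy)[3-methoxy-4-(triisopropylsilyloxy)phenyl]methyl}oxolan-2-yl methanesulfonate (formed in the flask) | COc1cc([C@H](OCOC)[C@@H]2COC(OS(C)(=O)=O)C2)ccc1O[Si](C(C)C)(C(C)C)C(C)C | intermediate
16 | triisopropyl{2-methoxy-4-[(R)-(methoxymethoxy)((3S)-2,3-dihydrofuran-3-yl)methyl]phenoxy}silane | COc1cc([C@H](OCOC)[C@@H]2COC=C2)ccc1O[Si](C(C)C)(C(C)C)C(C)C | intermediate
17 | 4-bromo-2-methoxyphenol | COc1cc(Br)ccc1O | starting material
18 | 1-bromo-3-methylbut-2-ene (prenyl bromide) | CC(C)=CCBr | starting material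
19 | 4-bromo-2-methoxy-1-(3-methylbut-2-enyloxy)benzene | COc1cc(Br)ccc1OCC=C(C)C | intermediate
20 | [3-methoxy-4-(3-methylbut-2-enyloxy)phenyl]lithium (formed in the flask) | COc1cc([Li])ccc1OCC=C(C)C | intermediate
21 | lithium triisopropoxy[3-methoxy-4-(3-methylbut-2-enyloxy)phenyl]borate (formed in the flask) | [Li+].COc1cc(ccc1OCC=C(C)C)[B-](OC(C)C)(OC(C)C)OC(C)C | intermediate
22 | potassium trifluoro[3-methoxy-4-(3-methylbut-2-enyloxy)phenyl]borate | [K+].COc1cc(ccc1OCC=C(C)C)[B-](F)(F)F | intermediate
23 | (1S,2R,5S)-6-methoxy-2-[3-methoxy-4-(triisopropylsilyloxy)phenyl]-3,7-dioxabicyclo[3.3.0]octane, C6 epimers (formed in the flask) | COc1cc([C@@H]2OC[C@@H]3[C@H]2COC3OC)ccc1O[Si](C(C)C)(C(C)C)C(C)C | intermediate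
24 | (1S,2R,5S,6R)-6-[3-methoxy-4-(3-methylbut-2-enyloxy)phenyl]-2-[3-methoxy-4-(triisopropylsilyloxy)phenyl]-3,7-dioxabicyclo[3.3.0]octane | COc1cc([C@@H]2OC[C@@H]3[C@H]2CO[C@H]3c2ccc(OCC=C(C)C)c(OC)c2)ccc1O[Si](C(C)C)(C(C)C)C(C)C | intermediate
25 | 2-methoxy-4-{(1S,2R,5S,6R)-6-[3-methoxy-4-(3-methylbut-2-enyloxy)phenyl]-3,7-dioxabicyclo[3.3.0]octan-2-yl}phenol | COc1cc([C@@H]2OC[C@@H]3[C@H]2CO[C@H]3c2ccc(OCC=C(C)C)c(OC)c2)ccc1O | target

**Step count**

Total steps: 11.
Longest linear sequence: 8 steps (2, 3, 4, 5, 6, 7, 10, 11 from compound 3; equally 1, 3, 4, 5, 6, 7, 10, 11 from vanillin).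

**Steps most likely to fail, with fallbacks**

Step 10 (proposed new method). Three processes may defeat it:
- Unreacted enol ether may attack the ionised bicyclic acetal of another molecule, giving oligomers before ring closure is complete.
- BF3 may cleave or shift the prenyl aryl ether.
- BF3 may ionise the electron-rich benzylic C–O bonds, opening the rings and epimerising C2 or C6.

The fallback sets out from 16 and comes back at 24, using known chemistry in separate steps. The TMSOTf-catalysed cyclisation is run alone and the bicyclic methyl acetal 23 is isolated. Exchange of its methoxy group with benzenesulfinic acid (PhSO2H, CaCl2, CH2Cl2, rt) should give the anomeric phenyl sulfone F1. The aryl Grignard reagent F2, made from bromide 19 and magnesium in THF, is combined with ZnBr2 and should displace the sulfone at rt through the same oxocarbenium ion, which is the known substitution of 2-sulfonyl cyclic ethers by arylzinc reagents. This gives 24 with the same convex-face selectivity and never exposes the prenyl ether to BF3.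

Step 7. Substitution at the anomeric carbon (chloride or lactol dimer formation) may outrun elimination, and the enol ether may be rehydrated by traces of acid on work-up.

The fallback sets out from lactol 14 and comes back at 16. Neutral thioacetalisation (PhSSPh, n-Bu3P, THF) should give the phenylthio acetal F3. Oxidation (mCPBA, CH2Cl2, −78 °C; no alkene is present at this stage) should give the sulfoxide F4. Thermal syn-elimination (toluene, i-Pr2NEt, 90 °C) should then give the dihydrofuran 16 without any sulfonate or acid.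

Step 4. Retro-aldol cleavage or dehydration of the electron-rich benzylic aldol may compete under prolonged exposure to base, and alkylation of the hindered hydroxyl may stay incomplete.

The fallback sets out from aldol 8 and comes back at alcohol 11. LiBH4 reduction is done first and should give the 1,3-diol F5, in which retro-aldol is no longer possible. Selective acylation of the primary hydroxyl (PivCl, pyridine, 0 °C) should give the pivalate F6. The MOM group is then put on the secondary hydroxyl (9, i-Pr2NEt, CH2Cl2) to give F7. DIBAL-H (CH2Cl2, −78 °C) removes the pivalate to give 11.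

**Further compounds**

F1 | step 10 | (1S,2R,5S)-2-[3-methoxy-4-(triisopropylsilyloxy)phenyl]-6-(phenylsulfonyl)-3,7-dioxabicyclo[3.3.0]octane, C6 epimers | COc1cc([C@@H]2OC[C@@H]3[C@H]2COC3S(=O)(=O)c2ccccc2)ccc1O[Si](C(C)C)(C(C)C)C(C)C
F2 | step 10 | [3-methoxy-4-(3-methylbut-2-enyloxy)phenyl]magnesium bromide | COc1cc([Mg]Br)ccc1OCC=C(C)C
F3 | step 7 | (4S)-4-{(R)-(methoxymethoxy)[3-methoxy-4-(triisopropylsilyloxy)phenyl]methyl}-2-(phenylthio)oxolane, C2 epimers | COc1cc([C@H](OCOC)[C@@H]2COC(Sc3ccccc3)C2)ccc1O[Si](C(C)C)(C(C)C)C(C)C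
F4 | step 7 | (4S)-4-{(R)-(methoxymethoxy)[3-methoxy-4-(triisopropylsilyloxy)phenyl]methyl}-2-(phenylsulfinyl)oxolane, mixture of isomers at C2 and sulfur | COc1cc([C@H](OCOC)[C@@H]2COC(S(=O)c3ccccc3)C2)ccc1O[Si](C(C)C)(C(C)C)C(C)C
F5 | step 4 | (1R,2S)-1-[3-methoxy-4-(triisopropylsilyloxy)phenyl]-2-(prop-2-enyl)propane-1,3-diol | COc1cc([C@H](O)[C@H](CO)CC=C)ccc1O[Si](C(C)C)(C(C)C)C(C)C
F6 | step 4 | (2S)-2-{(R)-hydroxy[3-methoxy-4-(triisopropylsilyloxy)phenyl]methyl}pent-4-enyl 2,2-dimethylpropanoate | COc1cc([C@H](O)[C@H](COC(=O)C(C)(C)C)CC=C)ccc1O[Si](C(C)C)(C(C)C)C(C)C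
F7 | step 4 | (2S)-2-{(R)-(methoxymethoxy)[3-methoxy-4-(triisopropylsilyloxy)phenyl]methyl}pent-4-enyl 2,2-dimethylpropanoate | COc1cc([C@H](OCOC)[C@H](COC(=O)C(C)(C)C)CC=C)ccc1O[Si](C(C)C)(C(C)C)C(C)C
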